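Ring positions are referred to by the chromone numbering of the target (O1, C2, C3, C4, C4a, C5–C8, C8a; ring B carbons primed), also in open-chain precursors.

## Analysis of the target

The target is an isoflavone: a 4H-chromen-4-one, made of benzo ring A fused to pyranone ring C, that carries a 3,4-dihydroxyphenyl ring B on C3. Ring A is fully substituted, with hydroxyls on C5 and C7, a (2R)-2-hydroxy-3-methylbut-3-enyl chain on C6 and a prenyl group on C8. The only stereocentre is the (R)-configured allylic carbinol of the C6 chain. It has no partner centre to be related to, so it must be brought in enantiopure or set by a reagent. The sensitive groups are the catechol (oxidation), the prenyl group ortho to the 7-hydroxyl (acid-induced chroman formation), and the secondary allylic alcohol beside an isopropenyl group (ionisation and ring closure onto O5 or O7). Two different alkenes rule out unselective hydrogenation and electrophilic reagents. The hard part is the hexasubstituted ring A: three different carbon substituents must be placed in a fixed order around a phloroglucinol core. Its three oxygens must also be told apart, since O8a becomes the ring oxygen while O5 and O7 end as free phenols. The strategy rests on the C3–C4 bond of ring C. C4 (on C4a) and C3 (bearing ring B) are both carbonyl-derived carbons, an aldehyde carbon and an aryl ketone carbon. They can be joined if the aldehyde is turned into an acyl anion equivalent, and O1 and C2 then form a simple ether tether from O8a.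

## Retrosynthetic reasoning

**26 from 25 (protecting groups).** The four phenols are masked as methoxymethyl acetals and the side-chain alcohol as a silyl ether in 25. An aliphatic acetal on the carbinol would need acid strong enough to endanger the prenyl phenol and the allylic alcohol. The silyl ether instead leaves under the same mild acidic methanolysis as the aryl acetals, so one operation frees all five hydroxyls.

**25 from 24 (C2=C3).** The double bond is traced back to a tertiary carbinol on C3. The hydroxyl sits on the carbon alpha to the ketone and the hydrogen to be lost on C2, so no enolate-driven elimination is possible. The forward step must activate the hydroxyl and remove a C2 hydrogen in a syn or ion-pair manner. Both C3 epimers of 24 converge on 25, so the configuration at C3 never has to be controlled.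

**24 from 23 (C3–C4, the key cut).** Of the bonds in ring C, C3–C1' and C2–C3 come ready-made in an aryl methyl ketone and C4–C4a comes with a formyl group. C3–C4 is the one carbon–carbon bond that must be made. Cutting it gives aldehyde 23 with a tethered aryl ketone. The forward reaction is a polarity-reversed, carbene-catalysed addition of the aldehyde carbon to the ketone, closing the six-membered ring.

**23 from 18 and 22 (O8a–C2).** The ether bond is cut to salicylaldehyde 18 and alpha-bromo ketone 22. The forward step is a Williamson alkylation, which requires O8a to be the only free hydroxyl of 18.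

**22 from 20 from 19.** The bromo ketone comes from acetophenone 19 by acetal protection of the catechol (20) and bromination at the methyl group through an enol derivative, avoiding acid.

**18 from 17, 15, 14, 12 and 13 (C4a–CHO, then C8–prenyl).** The formyl carbon is removed first. In 17 the position is the last unsubstituted ring carbon and lies ortho to the only free hydroxyl, so a phenoxide-directed formylation has one possible outcome. The prenyl group on C8 is traced through a [3,3] shift to tertiary allyl ether 15, made from propargyl ether 14, which is itself made from phenol 12 and chloride 13. In 12 the two ortho positions are equivalent by symmetry and the para position is occupied, so the rearrangement can give only one constitution.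

**12 from 11, 10, 8 and 7 (side-chain adjustment).** The isopropenyl group is traced to the methyl ketone 10 and this to the ester 8 and hydroxy ester 7. The carbinol carbon is untouched throughout. The aryl silyl ether of 11 is the temporary mask of O8a and is removed selectively to give 12.

**7 from 3 and 4 (C6–CH2), 3 from 2 from 1.** The bond between C6 and the chain is cut to an aryl metal (5, then 6) and epoxide 4. In 3 the carbon between the two acetal oxygens is the one that is metalated, and it is para to the silyl-protected O8a. Opening 4 at its unsubstituted carbon leaves the stereocentre alone, so the (R) configuration is bought, not made. Arene 3 comes from phloroglucinol 1 by way of bis-acetal 2, the step at which O8a is set apart from O5 and O7.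

## Alternatives that were turned down

Alternative 1: The disconnection is ring A itself, across C8–C8a, C6–C7 and C4a–C8a. It leads to cyclobutenone A2 (carrying C8a as carbonyl, C4a, C5 with an ethoxy group and C6 with the chiral chain) and siloxyalkyne A3 (C7 with its silyloxy group, C8 with the prenyl group). In the forward key step A2 opens on heating to a vinylketene, which adds to A3 in a [2+2] manner. Opening of the new four-membered ring and six-electron electrocyclisation then give phenol A1.
- For: the order of all substituents is written into the connectivity of the two partners, and the three oxygens arrive already distinct. No statistical protection and no directing-group argument is needed. On certainty of the ring A pattern this is stronger than the chosen route.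
- Against: A1 is only the counterpart of phenol 17. Ring C is still unmade, so formylation, ether formation and a ring C closure must follow in any case.
- Against: A2 needs a ketene–alkoxyalkyne cycloaddition from an enantiopure acid chloride, and A3 needs an ester-to-ynolate homologation. Each takes several steps, so the count exceeds the eleven steps to 17.
- Against: the ethyl group on O5 has no mild exit. Its removal beside a prenyl phenol, an allylic carbinol and a catechol would need a boron or aluminium halide, which those groups do not tolerate.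
- Comparison: the chosen route accepts a statistical first step and in return uses acetal protection that leaves in one mild operation.

Alternative 2: The disconnection is C3–C1' and O1–C2, giving enaminone A5 (ring A with C4, C3 and C2 in place) and catechol A6. In the forward key step A6 is oxidised to ortho-quinone A7 in the presence of A5. The nucleophilic C3 of the enaminone adds to the 4-position of A7, the diphenol re-forms, and the C8a hydroxyl displaces the amine at C2 to give A4.
- For: ring B comes from the cheapest unprotected partner, two bonds and ring C form in one flask at the right oxidation level, and no dehydration is needed. In convergence of the end game this is stronger than the chosen route.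
- Against: in A5 the oxidant meets a free C8a phenol ortho to a prenyl group on a very electron-rich ring. This is the classic setting for oxidation to an ortho-quinone methide and closure to a dimethylchromene.
- Against: product A4 is a more electron-rich diphenol than A6 and should be oxidised in preference, inviting a second addition. A7 also self-condenses.
- Against: A5 needs an acetyl and not a formyl group on C4a. On this acetal-protected ring that means aldehyde 18, methyl addition, oxidation and aminomethylenation, three more steps before the key step, so the economy is lost.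
- Comparison: the chosen route is redox-neutral from 18 onward, takes the C3–C1' bond ready-made from 19, and exposes the catechol only in the last step.

Alternative 3: The disconnection is O1–C8a, C4–C4a and O1–C2, giving aryne A11 (from silyl triflate A10) and acrylic acid A9. In the forward key step fluoride releases A11 and the carboxylate of A9 adds through oxygen at C8a. The aryl anion at C4a then attacks the acyl carbon, and the freed phenoxide adds to the beta-carbon with loss of the methoxy group to give A8.
- For: this is the most convergent option, with three bonds formed, the chromone oxidation level reached directly and no dehydration. The inductive effect of the C5 oxygen should steer the nucleophile to the remote aryne carbon C8a, which is the right sense. On bonds formed per step it is stronger than the benzoin closure.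
- Against: A10 is a hexasubstituted arene with vicinal silyl and triflate groups. It could only come from a phenol like 17 by bromination, O-silylation, halogen–metal exchange with silyl migration, and triflation. That is more steps than the two that take 17 to 23.
- Against: A11 is flanked on both sides, the prenyl group beside the triple bond offers allylic hydrogens for ene-type self-quenching, and the acyl transfer must occur at the more hindered end.
- Against: the fluoride trigger excludes silyl protection, so the side-chain alcohol is an alkyl acetal in A8. Its removal needs acid strong enough to threaten the prenyl phenol. A9 is a further multi-step fragment.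
- Comparison: the chosen route gives up convergence for a precursor reachable by ordinary phenol chemistry and puts the risk in one well-understood catalytic step.

Key step: step 15

Remark: the carbinol centre is (R) as read from the SMILES. The ester carbon of 4 and the isopropenyl carbon of the target hold the same CIP rank, so the descriptor stays (R) from 4 to 26.
Remark: the tertiary propargylic chloride 13 is used as the commercial, activated form of 2-methylbut-3-yn-2-ol.
Remark: the side-chain alcohol is carried as a tert-butyldimethylsilyl ether and O8a is masked as a triisopropylsilyl ether during metalation.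

## Route

Step 1
Reactants: 1 phloroglucinol (benzene-1,3,5-triol)
Product: 2 3,5-bis(methoxymethoxy)phenol
Conditions: MOMCl (2.0 equiv), i-Pr2NEt, DMF, 0 °C → rt; chromatography
Reagents that add atoms: chloromethyl methyl ether, COCCl
Why: Williamson-type O-alkylation of the phenoxides; the three hydroxyls of 1 are equivalent, so the reaction is statistical and 2 is separated from the mono- and tris-ethers, which can be recycled. It leaves one free oxygen, the future O8a.

Step 2
Reactants: 2 3,5-bis(methoxymethoxy)phenol
Product: 3 [3,5-bis(methoxymethoxy)phenoxy]triisopropylsilane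
Conditions: TIPSCl, imidazole, DMF, rt
Reagents that add atoms: chlorotriisopropylsilane, CC(C)[Si](Cl)(C(C)C)C(C)C
Why: Silylation of the remaining phenol; the bulky silyl ether is inert to alkyllithiums, shields its two ortho positions, and can later be removed by fluoride without touching the MOM acetals.

Step 3
Reactants: 3 [3,5-bis(methoxymethoxy)phenoxy]triisopropylsilane; 4 methyl (R)-glycidate (methyl (2R)-oxirane-2-carboxylate)
Product: 7 methyl (2R)-3-[2,6-bis(methoxymethoxy)-4-(triisopropylsilyloxy)phenyl]-2-hydroxypropanoate, via aryllithium 5 (not isolated), via arylmagnesium bromide 6 (not isolated)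
Conditions: n-BuLi, THF, 0 °C; MgBr2·OEt2, 0 °C; CuI (10 mol%), then 4, −40 → −20 °C; aq NH4Cl
Reagents that add atoms: none
Why: Directed ortho-metalation takes place at the carbon flanked by both MOM ethers, giving 5; transmetalation to 6 and copper-catalysed SN2 opening of the epoxide at its unsubstituted carbon form the C6–CH2 bond. The stereocentre of 4 is not a reacting centre and is carried over as the (R)-carbinol; the low temperature keeps the aryl metal away from the ester.

Step 4
Reactants: 7 methyl (2R)-3-[2,6-bis(methoxymethoxy)-4-(triisopropylsilyloxy)phenyl]-2-hydroxypropanoate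
Product: 8 methyl (2R)-3-[2,6-bis(methoxymethoxy)-4-(triisopropylsilyloxy)phenyl]-2-(tert-butyldimethylsilyloxy)propanoate
Conditions: TBSCl, imidazole, DMF, rt
Reagents that add atoms: tert-butyldimethylsilyl chloride, CC(C)(C)[Si](C)(C)Cl
Why: Standard silylation of a secondary alcohol; the chloride/imidazole protocol is used because a silyl triflate could attack the MOM acetals.

Step 5
Reactants: 8 methyl (2R)-3-[2,6-bis(methoxymethoxy)-4-(triisopropylsilyloxy)phenyl]-2-(tert-butyldimethylsilyloxy)propanoate
Product: 10 (3R)-4-[2,6-bis(methoxymethoxy)-4-(triisopropylsilyloxy)phenyl]-3-(tert-butyldimethylsilyloxy)butan-2-one, via Weinreb amide 9 (not isolated)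
Conditions: MeNH(OMe)·HCl, i-PrMgCl, THF, −20 °C; then MeMgBr, −20 → 0 °C; aq NH4Cl
Reagents that add atoms: methylmagnesium bromide, C[Mg]Br
Why: Aminolysis of the ester by the magnesium amide gives Weinreb amide 9, whose chelated tetrahedral adduct with MeMgBr stops at the ketone stage (Weinreb ketone synthesis, run in one pot). The alpha-silyloxy centre is not enolised under these conditions.

Step 6
Reactants: 10 (3R)-4-[2,6-bis(methoxymethoxy)-4-(triisopropylsilyloxy)phenyl]-3-(tert-butyldimethylsilyloxy)butan-2-one
Product: 11 {4-[(2R)-2-(tert-butyldimethylsilyloxy)-3-methylbut-3-en-1-yl]-3,5-bis(methoxymethoxy)phenoxy}triisopropylsilane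
Conditions: Ph3PCH3Br, KN(SiMe3)2, THF, 0 °C; then 10, −78 → 0 °C
Reagents that add atoms: methyltriphenylphosphonium bromide, C[P+](c1ccccc1)(c1ccccc1)c1ccccc1.[Br-]
Why: Wittig methylenation of a methyl ketone; the ylide is pre-formed with a slight deficit of base and the ketone is added cold, so the alpha-silyloxy stereocentre should not epimerise.

Step 7
Reactants: 11 {4-[(2R)-2-(tert-butyldimethylsilyloxy)-3-methylbut-3-en-1-yl]-3,5-bis(methoxymethoxy)phenoxy}triisopropylsilane
Product: 12 4-[(2R)-2-(tert-butyldimethylsilyloxy)-3-methylbut-3-en-1-yl]-3,5-bis(methoxymethoxy)phenol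
Conditions: TBAF (1.05 equiv), THF, −20 → 0 °C; aq NH4Cl
Reagents that add atoms: none
Why: Fluoride cleaves the aryl silyl ether far faster than the hindered secondary alkyl silyl ether, because phenoxide is the better leaving group; with one equivalent at low temperature only O8a should be freed.

Step 8
Reactants: 12 4-[(2R)-2-(tert-butyldimethylsilyloxy)-3-methylbut-3-en-1-yl]-3,5-bis(methoxymethoxy)phenol; 13 3-chloro-3-methylbut-1-yne
Product: 14 tert-butyl{[(2R)-1-{2,6-bis(methoxymethoxy)-4-[(2-methylbut-3-yn-2-yl)oxy]phenyl}-3-methylbut-3-en-2-yl]oxy}dimethylsilane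
Conditions: CuCl2·2H2O (1 mol%), DBU, MeCN, 0 °C
Reagents that add atoms: none
Why: Copper-catalysed O-alkylation of a phenol by a tertiary propargylic chloride gives the tertiary ether that a plain SN2 reaction cannot; the phenol has two unhindered ortho positions.

Step 9
Reactants: 14 tert-butyl{[(2R)-1-{2,6-bis(methoxymethoxy)-4-[(2-methylbut-3-yn-2-yl)oxy]phenyl}-3-methylbut-3-en-2-yl]oxy}dimethylsilane
Product: 15 tert-butyl{[(2R)-1-{2,6-bis(methoxymethoxy)-4-[(2-methylbut-3-en-2-yl)oxy]phenyl}-3-methylbut-3-en-2-yl]oxy}dimethylsilane
Conditions: H2 (1 atm), Pd/CaCO3 poisoned with Pb(OAc)2 (Lindlar catalyst), quinoline, EtOAc, rt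
Reagents that add atoms: none
Why: Lindlar semihydrogenation stops at the terminal alkene; the poisoned catalyst should not reduce the 1,1-disubstituted alkene of the side chain, and uptake is stopped after one equivalent.

Step 10
Reactants: 15 tert-butyl{[(2R)-1-{2,6-bis(methoxymethoxy)-4-[(2-methylbut-3-en-2-yl)oxy]phenyl}-3-methylbut-3-en-2-yl]oxy}dimethylsilane
Product: 17 4-[(2R)-2-(tert-butyldimethylsilyloxy)-3-methylbut-3-en-1-yl]-3,5-bis(methoxymethoxy)-2-(3-methylbut-2-en-1-yl)phenol, via cyclohexadienone 16 (not isolated)
Conditions: PhNEt2, 120 °C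
Reagents that add atoms: none
Why: Aromatic Claisen rearrangement: the [3,3] shift delivers the allyl unit with allylic inversion to an ortho carbon as a linear prenyl group, and dienone 16 tautomerises to the phenol. The two ortho positions are equivalent by symmetry and the para position is blocked, so one constitution is expected; the weakly basic solvent suppresses acid-catalysed chroman formation.

Step 11
Reactants: 17 4-[(2R)-2-(tert-butyldimethylsilyloxy)-3-methylbut-3-en-1-yl]-3,5-bis(methoxymethoxy)-2-(3-methylbut-2-en-1-yl)phenol
Product: 18 3-[(2R)-2-(tert-butyldimethylsilyloxy)-3-methylbut-3-en-1-yl]-6-hydroxy-2,4-bis(methoxymethoxy)-5-(3-methylbut-2-en-1-yl)benzaldehyde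
Conditions: MgCl2, Et3N, (CH2O)n, THF, reflux
Reagents that add atoms: paraformaldehyde (as formaldehyde), C=O
Why: Magnesium-mediated ortho-formylation: the magnesium phenoxide delivers formaldehyde to the ortho carbon through a chelate, and the benzylic alkoxide is oxidised by a second formaldehyde through hydride transfer. Only one ring position is unsubstituted and it is ortho to the sole free hydroxyl; acetals, silyl ether and both alkenes are inert.

Step 12
Reactants: 19 3',4'-dihydroxyacetophenone
Product: 20 1-[3,4-bis(methoxymethoxy)phenyl]ethan-1-one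
Conditions: MOMCl, i-Pr2NEt, CH2Cl2, 0 °C → rt
Reagents that add atoms: chloromethyl methyl ether, COCCl
Why: Exhaustive acetal protection of the catechol, so that ring B survives base, the carbene step and dehydration and is unmasked with ring A at the end.

Step 13
Reactants: 20 1-[3,4-bis(methoxymethoxy)phenyl]ethan-1-one
Product: 22 2-bromo-1-[3,4-bis(methoxymethoxy)phenyl]ethan-1-one, via silyl enol ether 21 (not isolated)
Conditions: LiN(SiMe3)2, TMSCl, THF, −78 °C; then NBS, −78 → 0 °C
Reagents that add atoms: N-bromosuccinimide, O=C1CCC(=O)N1Br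
Why: Kinetic enolisation with in situ silylation gives silyl enol ether 21, which NBS brominates at carbon. This avoids the hydrogen bromide released in direct ketone bromination, which would cleave the MOM acetals.

Step 14
Reactants: 18 3-[(2R)-2-(tert-butyldimethylsilyloxy)-3-methylbut-3-en-1-yl]-6-hydroxy-2,4-bis(methoxymethoxy)-5-(3-methylbut-2-en-1-yl)benzaldehyde; 22 2-bromo-1-[3,4-bis(methoxymethoxy)phenyl]ethan-1-one
Product: 23 6-{2-[3,4-bis(methoxymethoxy)phenyl]-2-oxoethoxy}-3-[(2R)-2-(tert-butyldimethylsilyloxy)-3-methylbut-3-en-1-yl]-2,4-bis(methoxymethoxy)-5-(3-methylbut-2-en-1-yl)benzaldehyde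
Conditions: K2CO3, acetone, rt
Reagents that add atoms: none
Why: Williamson ether synthesis with a highly reactive alpha-halo ketone; O8a is the only free hydroxyl. Mild base at room temperature is used so that the product does not go on to intramolecular aldol condensation (Rap–Stoermer benzofuran formation).

Step 15
Reactants: 23 6-{2-[3,4-bis(methoxymethoxy)phenyl]-2-oxoethoxy}-3-[(2R)-2-(tert-butyldimethylsilyloxy)-3-methylbut-3-en-1-yl]-2,4-bis(methoxymethoxy)-5-(3-methylbut-2-en-1-yl)benzaldehyde
Product: 24 3-[3,4-bis(methoxymethoxy)phenyl]-6-[(2R)-2-(tert-butyldimethylsilyloxy)-3-methylbut-3-en-1-yl]-3-hydroxy-5,7-bis(methoxymethoxy)-8-(3-methylbut-2-en-1-yl)-2,3-dihydro-4H-chromen-4-one (both C3 epimers)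
Conditions: 2-(pentafluorophenyl)-6,7-dihydro-5H-pyrrolo[2,1-c][1,2,4]triazol-2-ium tetrafluoroborate (20 mol%), Et3N (20 mol%), THF, 40 °C, argon
Reagents that add atoms: none
Why: Deprotonation of the triazolium salt gives the carbene, which adds to the aldehyde carbon (C4); proton transfer gives the Breslow intermediate, whose nucleophilic carbon attacks the tethered ketone carbon (C3), and proton transfer with release of the carbene gives the acyloin. The closest known reaction type is the carbene-catalysed intramolecular crossed aldehyde–ketone benzoin of 2-(2-aryl-2-oxoethoxy)benzaldehydes to 3-hydroxychroman-4-ones. Ring C closes in the 6-exo-trig mode, the ring comprising C4, C4a, C8a, O1, C2 and C3 with the ketone oxygen exocyclic. The new C3 carbinol centre is not controlled, since neither the achiral catalyst nor the remote side-chain centre biases it, and it need not be, because step 16 erases it; 24 is carried on as the epimer pair. The required chemoselectivity, aldehyde as donor and ketone as acceptor, is inherent: only the aldehyde has the C–H needed to form a Breslow intermediate, and the ketone is held six atoms away, so cyclisation should outrun homo-benzoin coupling of the doubly ortho-substituted aldehyde. A small bicyclic triazolium with an electron-poor N-aryl group is chosen because Et3N suffices to turn it over, and this base is too weak to enolise the phenacyl CH2 appreciably, which holds back the competing aldol path to a 2-aroylbenzofuran. Both alkenes, the silyl ether and the MOM acetals are inert to the carbene, and air is excluded to prevent oxidation of the Breslow intermediate.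

Step 16
Reactants: 24 3-[3,4-bis(methoxymethoxy)phenyl]-6-[(2R)-2-(tert-butyldimethylsilyloxy)-3-methylbut-3-en-1-yl]-3-hydroxy-5,7-bis(methoxymethoxy)-8-(3-methylbut-2-en-1-yl)-2,3-dihydro-4H-chromen-4-one
Product: 25 3-[3,4-bis(methoxymethoxy)phenyl]-6-[(2R)-2-(tert-butyldimethylsilyloxy)-3-methylbut-3-en-1-yl]-5,7-bis(methoxymethoxy)-8-(3-methylbut-2-en-1-yl)-4H-chromen-4-one
Conditions: Burgess reagent (methyl N-(triethylammoniosulfonyl)carbamate), PhMe, 60 °C
Reagents that add atoms: none
Why: The hydroxyl to be lost is on the carbon alpha to the ketone and the hydrogen on C2, so an enolate pathway is not available; the Burgess reagent converts the tertiary benzylic carbinol into a sulfamate that ionises to a tight ion pair, stabilised by electron-rich ring B, and loses a C2 hydrogen syn (Ei-type dehydration) to give the conjugated chromone. Both C3 epimers have a syn hydrogen on C2 and converge on 25; no other free hydroxyl is present.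

Step 17
Reactants: 25 3-[3,4-bis(methoxymethoxy)phenyl]-6-[(2R)-2-(tert-butyldimethylsilyloxy)-3-methylbut-3-en-1-yl]-5,7-bis(methoxymethoxy)-8-(3-methylbut-2-en-1-yl)-4H-chromen-4-one
Product: 26 3-(3,4-dihydroxyphenyl)-5,7-dihydroxy-6-[(2R)-2-hydroxy-3-methylbut-3-en-1-yl]-8-(3-methylbut-2-en-1-yl)-4H-chromen-4-one (CNP0305771.1)
Conditions: HCl (3 M aq), MeOH, rt → 40 °C
Reagents that add atoms: none
Why: Acid-catalysed acetal exchange with methanol removes the four aryl MOM groups, and solvolysis removes the secondary silyl ether in the same operation. Dilute acid and moderate temperature are chosen to stay below the threshold for cyclisation of the prenyl phenol or ionisation of the allylic carbinol; the stereocentre is not involved.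

## Compound list

1 | phloroglucinol | Oc1cc(O)cc(O)c1 | starting material
2 | 3,5-bis(methoxymethoxy)phenol | COCOc1cc(O)cc(OCOC)c1 | intermediate
3 | [3,5-bis(methoxymethoxy)phenoxy]triisopropylsilane | COCOc1cc(OCOC)cc(O[Si](C(C)C)(C(C)C)C(C)C)c1 | intermediate
4 | methyl (R)-glycidate | COC(=O)[C@H]1CO1 | starting material
5 | [2,6-bis(methoxymethoxy)-4-(triisopropylsilyloxy)phenyl]lithium | [Li]c1c(OCOC)cc(O[Si](C(C)C)(C(C)C)C(C)C)cc1OCOC | intermediate
6 | [2,6-bis(methoxymethoxy)-4-(triisopropylsilyloxy)phenyl]magnesium bromide | Br[Mg]c1c(OCOC)cc(O[Si](C(C)C)(C(C)C)C(C)C)cc1OCOC | intermediate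
7 | methyl (2R)-3-[2,6-bis(methoxymethoxy)-4-(triisopropylsilyloxy)phenyl]-2-hydroxypropanoate | COC(=O)[C@H](O)Cc1c(OCOC)cc(O[Si](C(C)C)(C(C)C)C(C)C)cc1OCOC | intermediate
8 | methyl (2R)-3-[2,6-bis(methoxymethoxy)-4-(triisopropylsilyloxy)phenyl]-2-(tert-butyldimethylsilyloxy)propanoate | COC(=O)[C@H](O[Si](C)(C)C(C)(C)C)Cc1c(OCOC)cc(O[Si](C(C)C)(C(C)C)C(C)C)cc1OCOC | intermediate
9 | (2R)-3-[2,6-bis(methoxymethoxy)-4-(triisopropylsilyloxy)phenyl]-2-(tert-butyldimethylsilyloxy)-N-methoxy-N-methylpropanamide | CON(C)C(=O)[C@H](O[Si](C)(C)C(C)(C)C)Cc1c(OCOC)cc(O[Si](C(C)C)(C(C)C)C(C)C)cc1OCOC | intermediate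
10 | (3R)-4-[2,6-bis(methoxymethoxy)-4-(triisopropylsilyloxy)phenyl]-3-(tert-butyldimethylsilyloxy)butan-2-one | CC(=O)[C@H](O[Si](C)(C)C(C)(C)C)Cc1c(OCOC)cc(O[Si](C(C)C)(C(C)C)C(C)C)cc1OCOC | intermediate
11 | {4-[(2R)-2-(tert-butyldimethylsilyloxy)-3-methylbut-3-en-1-yl]-3,5-bis(methoxymethoxy)phenoxy}triisopropylsilane | C=C(C)[C@H](O[Si](C)(C)C(C)(C)C)Cc1c(OCOC)cc(O[Si](C(C)C)(C(C)C)C(C)C)cc1OCOC | intermediate
12 | 4-[(2R)-2-(tert-butyldimethylsilyloxy)-3-methylbut-3-en-1-yl]-3,5-bis(methoxymethoxy)phenol | C=C(C)[C@H](O[Si](C)(C)C(C)(C)C)Cc1c(OCOC)cc(O)cc1OCOC | intermediate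
13 | 3-chloro-3-methylbut-1-yne | C#CC(C)(C)Cl | starting material
14 | tert-butyl{[(2R)-1-{2,6-bis(methoxymethoxy)-4-[(2-methylbut-3-yn-2-yl)oxy]phenyl}-3-methylbut-3-en-2-yl]oxy}dimethylsilane | C=C(C)[C@H](O[Si](C)(C)C(C)(C)C)Cc1c(OCOC)cc(OC(C)(C)C#C)cc1OCOC | intermediate
15 | tert-butyl{[(2R)-1-{2,6-bis(methoxymethoxy)-4-[(2-methylbut-3-en-2-yl)oxy]phenyl}-3-methylbut-3-en-2-yl]oxy}dimethylsilane | C=C(C)[C@H](O[Si](C)(C)C(C)(C)C)Cc1c(OCOC)cc(OC(C)(C)C=C)cc1OCOC | intermediate
16 | 4-[(2R)-2-(tert-butyldimethylsilyloxy)-3-methylbut-3-en-1-yl]-3,5-bis(methoxymethoxy)-6-(3-methylbut-2-en-1-yl)cyclohexa-2,4-dien-1-one (C6 epimers) | C=C(C)[C@H](O[Si](C)(C)C(C)(C)C)CC1=C(OCOC)C(CC=C(C)C)C(=O)C=C1OCOC | intermediate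
17 | 4-[(2R)-2-(tert-butyldimethylsilyloxy)-3-methylbut-3-en-1-yl]-3,5-bis(methoxymethoxy)-2-(3-methylbut-2-en-1-yl)phenol | C=C(C)[C@H](O[Si](C)(C)C(C)(C)C)Cc1c(OCOC)cc(O)c(CC=C(C)C)c1OCOC | intermediate
18 | 3-[(2R)-2-(tert-butyldimethylsilyloxy)-3-methylbut-3-en-1-yl]-6-hydroxy-2,4-bis(methoxymethoxy)-5-(3-methylbut-2-en-1-yl)benzaldehyde | C=C(C)[C@H](O[Si](C)(C)C(C)(C)C)Cc1c(OCOC)c(C=O)c(O)c(CC=C(C)C)c1OCOC | intermediate
19 | 3',4'-dihydroxyacetophenone | CC(=O)c1ccc(O)c(O)c1 | starting material
20 | 1-[3,4-bis(methoxymethoxy)phenyl]ethan-1-one | CC(=O)c1ccc(OCOC)c(OCOC)c1 | intermediate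
21 | {1-[3,4-bis(methoxymethoxy)phenyl]ethenyloxy}trimethylsilane | C=C(O[Si](C)(C)C)c1ccc(OCOC)c(OCOC)c1 | intermediate
22 | 2-bromo-1-[3,4-bis(methoxymethoxy)phenyl]ethan-1-one | O=C(CBr)c1ccc(OCOC)c(OCOC)c1 | intermediate
23 | 6-{2-[3,4-bis(methoxymethoxy)phenyl]-2-oxoethoxy}-3-[(2R)-2-(tert-butyldimethylsilyloxy)-3-methylbut-3-en-1-yl]-2,4-bis(methoxymethoxy)-5-(3-methylbut-2-en-1-yl)benzaldehyde | C=C(C)[C@H](O[Si](C)(C)C(C)(C)C)Cc1c(OCOC)c(CC=C(C)C)c(OCC(=O)c2ccc(OCOC)c(OCOC)c2)c(C=O)c1OCOC | intermediate
24 | 3-[3,4-bis(methoxymethoxy)phenyl]-6-[(2R)-2-(tert-butyldimethylsilyloxy)-3-methylbut-3-en-1-yl]-3-hydroxy-5,7-bis(methoxymethoxy)-8-(3-methylbut-2-en-1-yl)-2,3-dihydro-4H-chromen-4-one (C3 epimers) | C=C(C)[C@H](O[Si](C)(C)C(C)(C)C)Cc1c(OCOC)c(CC=C(C)C)c2OCC(O)(c3ccc(OCOC)c(OCOC)c3)C(=O)c2c1OCOC | intermediate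
25 | 3-[3,4-bis(methoxymethoxy)phenyl]-6-[(2R)-2-(tert-butyldimethylsilyloxy)-3-methylbut-3-en-1-yl]-5,7-bis(methoxymethoxy)-8-(3-methylbut-2-en-1-yl)-4H-chromen-4-one | C=C(C)[C@H](O[Si](C)(C)C(C)(C)C)Cc1c(OCOC)c(CC=C(C)C)c2occ(-c3ccc(OCOC)c(OCOC)c3)c(=O)c2c1OCOC | intermediate
26 | 3-(3,4-dihydroxyphenyl)-5,7-dihydroxy-6-[(2R)-2-hydroxy-3-methylbut-3-en-1-yl]-8-(3-methylbut-2-en-1-yl)-4H-chromen-4-one | C=C(C)[C@H](O)Cc1c(O)c(CC=C(C)C)c2occ(-c3ccc(O)c(O)c3)c(=O)c2c1O | target

## Step count and least certain steps

Total step count: 17. Longest linear sequence: 15 steps (steps 1–11 and 14–17, from phloroglucinol); the ring B branch is steps 12–13.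

**Step 15 (key step).** The aldehyde is doubly ortho-substituted and electron-rich, so formation of the Breslow intermediate may be slow. Base-mediated enolisation of the phenacyl ketone with aldol closure onto the aldehyde (Rap–Stoermer benzofuran formation), or air oxidation of the aldehyde, could then take over. The fallback sets out from 18 and gives up the benzoin closure in favour of a cross-coupling construction of the C3–C1' bond. Addition of MeMgBr to 18 would give 2-[(1-hydroxyethyl)]phenol F1, and MnO2 oxidation would give the 2-hydroxyacetophenone F2. Heating with Me2NCH(OMe)2 would give enaminone F3, and I2/pyridine in CHCl3 would close ring C to the 3-iodochromone F4. Suzuki–Miyaura coupling (Pd(PPh3)4, K2CO3, DME/H2O) with [3,4-bis(methoxymethoxy)phenyl]boronic acid F6 would then give 25, where the route is rejoined. F6 would be made from 4-bromocatechol through 4-bromo-1,2-bis(methoxymethoxy)benzene F5 by bromine–lithium exchange and B(OiPr)3.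

**Step 3.** Bromide from the magnesium salts may open the activated epoxide, the aryl metal may attack the ester, or transfer of the di-ortho-substituted aryl group may be sluggish. The fallback sets out from 3 and makes the stereocentre by reagent control. Aryllithium 5 would be alkylated with prenyl bromide (CuI cat.) to the prenylarene F7. Shi epoxidation (D-fructose-derived ketone, Oxone (2KHSO5·KHSO4·K2SO4), buffered MeCN/dimethoxymethane, 0 °C) should give the (R)-epoxide F8, with the face set by the spiro transition state of the chiral dioxirane. Isomerisation with diethylaluminium 2,2,6,6-tetramethylpiperidide would remove a methyl proton and give allylic alcohol F9 with the C–O bond at the stereocentre intact. Silylation (TBSCl, imidazole) would give 11, where the route is rejoined.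

**Step 11.** Formylation may stall at a position hemmed in by the phenoxide, a MOM ether and the buttressed neighbours, or the magnesium salt may promote cyclisation of the ortho-prenyl phenol. The fallback sets out from 12 and reverses the order of formylation and Claisen rearrangement. Formylation of 12 under the same magnesium conditions, with two equivalent open sites and no prenyl group, would give salicylaldehyde F10. Copper-catalysed etherification with 13 would give propargyl ether F11, and Lindlar hydrogenation would give allyl ether F12. Claisen rearrangement to the only free ortho position would give 18, where the route is rejoined.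

**Step 16.** Sulfamate formation at the crowded tertiary carbinol may fail, or ionisation may be followed by an alpha-ketol-type skeletal shift instead of proton loss from C2. The fallback sets out from 24 and replaces dehydration by reduction and re-oxidation. SmI2 in THF/MeOH would cleave the alpha-hydroxyl reductively to the isoflavanone F13. LiN(SiMe3)2 and PhSeBr would give the alpha-phenylselanyl ketone F14, and H2O2 oxidation with selenoxide syn-elimination toward C2 would give 25, where the route is rejoined.

**Step 17.** Before the last acetal is gone, acid may cyclise the prenyl group onto the freed 7-hydroxyl, or ionise the allylic carbinol with ring closure onto O5 or O7. The fallback sets out from 25 and avoids free Brønsted acid. TBAF would remove the silyl ether to give the tetra-MOM alcohol F15. TMSOTf with 2,2'-bipyridyl in MeCN at 0 °C would then exchange the four aryl MOM ethers for aryl trimethylsilyl ethers, which water hydrolyses to give 26.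

## Further compounds

F1 | step 15 | 2-[(2R)-2-(tert-butyldimethylsilyloxy)-3-methylbut-3-en-1-yl]-5-(1-hydroxyethyl)-1,3-bis(methoxymethoxy)-... phenol: 3-[(2R)-2-(tert-butyldimethylsilyloxy)-3-methylbut-3-en-1-yl]-6-hydroxy-2,4-bis(methoxymethoxy)-5-(3-methylbut-2-en-1-yl)phenyl methyl carbinol (carbinol epimers) | C=C(C)[C@H](O[Si](C)(C)C(C)(C)C)Cc1c(OCOC)c(C(C)O)c(O)c(CC=C(C)C)c1OCOC
F2 | step 15 | 1-{3-[(2R)-2-(tert-butyldimethylsilyloxy)-3-methylbut-3-en-1-yl]-6-hydroxy-2,4-bis(methoxymethoxy)-5-(3-methylbut-2-en-1-yl)phenyl}ethan-1-one | C=C(C)[C@H](O[Si](C)(C)C(C)(C)C)Cc1c(OCOC)c(C(C)=O)c(O)c(CC=C(C)C)c1OCOC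
F3 | step 15 | (E)-1-{3-[(2R)-2-(tert-butyldimethylsilyloxy)-3-methylbut-3-en-1-yl]-6-hydroxy-2,4-bis(methoxymethoxy)-5-(3-methylbut-2-en-1-yl)phenyl}-3-(dimethylamino)prop-2-en-1-one | C=C(C)[C@H](O[Si](C)(C)C(C)(C)C)Cc1c(OCOC)c(C(=O)/C=C/N(C)C)c(O)c(CC=C(C)C)c1OCOC
F4 | step 15 | 6-[(2R)-2-(tert-butyldimethylsilyloxy)-3-methylbut-3-en-1-yl]-3-iodo-5,7-bis(methoxymethoxy)-8-(3-methylbut-2-en-1-yl)-4H-chromen-4-one | C=C(C)[C@H](O[Si](C)(C)C(C)(C)C)Cc1c(OCOC)c(CC=C(C)C)c2occ(I)c(=O)c2c1OCOC
F5 | step 15 | 4-bromo-1,2-bis(methoxymethoxy)benzene | COCOc1ccc(Br)cc1OCOC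
F6 | step 15 | [3,4-bis(methoxymethoxy)phenyl]boronic acid | COCOc1ccc(B(O)O)cc1OCOC
F7 | step 3 | [3,5-bis(methoxymethoxy)-4-(3-methylbut-2-en-1-yl)phenoxy]triisopropylsilane | CC(C)=CCc1c(OCOC)cc(O[Si](C(C)C)(C(C)C)C(C)C)cc1OCOC
F8 | step 3 | {4-{[(2R)-3,3-dimethyloxiran-2-yl]methyl}-3,5-bis(methoxymethoxy)phenoxy}triisopropylsilane | CC1(C)O[C@@H]1Cc1c(OCOC)cc(O[Si](C(C)C)(C(C)C)C(C)C)cc1OCOC
F9 | step 3 | (2R)-1-[2,6-bis(methoxymethoxy)-4-(triisopropylsilyloxy)phenyl]-3-methylbut-3-en-2-ol | C=C(C)[C@H](O)Cc1c(OCOC)cc(O[Si](C(C)C)(C(C)C)C(C)C)cc1OCOC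
F10 | step 11 | 3-[(2R)-2-(tert-butyldimethylsilyloxy)-3-methylbut-3-en-1-yl]-6-hydroxy-2,4-bis(methoxymethoxy)benzaldehyde | C=C(C)[C@H](O[Si](C)(C)C(C)(C)C)Cc1c(OCOC)cc(O)c(C=O)c1OCOC
F11 | step 11 | 3-[(2R)-2-(tert-butyldimethylsilyloxy)-3-methylbut-3-en-1-yl]-2,4-bis(methoxymethoxy)-6-[(2-methylbut-3-yn-2-yl)oxy]benzaldehyde | C=C(C)[C@H](O[Si](C)(C)C(C)(C)C)Cc1c(OCOC)cc(OC(C)(C)C#C)c(C=O)c1OCOC
F12 | step 11 | 3-[(2R)-2-(tert-butyldimethylsilyloxy)-3-methylbut-3-en-1-yl]-2,4-bis(methoxymethoxy)-6-[(2-methylbut-3-en-2-yl)oxy]benzaldehyde | C=C(C)[C@H](O[Si](C)(C)C(C)(C)C)Cc1c(OCOC)cc(OC(C)(C)C=C)c(C=O)c1OCOC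
F13 | step 16 | 3-[3,4-bis(methoxymethoxy)phenyl]-6-[(2R)-2-(tert-butyldimethylsilyloxy)-3-methylbut-3-en-1-yl]-5,7-bis(methoxymethoxy)-8-(3-methylbut-2-en-1-yl)-2,3-dihydro-4H-chromen-4-one (C3 epimers) | C=C(C)[C@H](O[Si](C)(C)C(C)(C)C)Cc1c(OCOC)c(CC=C(C)C)c2OCC(c3ccc(OCOC)c(OCOC)c3)C(=O)c2c1OCOC
F14 | step 16 | 3-[3,4-bis(methoxymethoxy)phenyl]-6-[(2R)-2-(tert-butyldimethylsilyloxy)-3-methylbut-3-en-1-yl]-5,7-bis(methoxymethoxy)-8-(3-methylbut-2-en-1-yl)-3-(phenylselanyl)-2,3-dihydro-4H-chromen-4-one (C3 epimers) | C=C(C)[C@H](O[Si](C)(C)C(C)(C)C)Cc1c(OCOC)c(CC=C(C)C)c2OCC([Se]c3ccccc3)(c3ccc(OCOC)c(OCOC)c3)C(=O)c2c1OCOC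
F15 | step 17 | 3-[3,4-bis(methoxymethoxy)phenyl]-6-[(2R)-2-hydroxy-3-methylbut-3-en-1-yl]-5,7-bis(methoxymethoxy)-8-(3-methylbut-2-en-1-yl)-4H-chromen-4-one | C=C(C)[C@H](O)Cc1c(OCOC)c(CC=C(C)C)c2occ(-c3ccc(OCOC)c(OCOC)c3)c(=O)c2c1OCOC
A1 | alternative 1 | 5-ethoxy-2-(3-methylbut-2-en-1-yl)-3-(triisopropylsilyloxy)-4-[(2R)-2-(tert-butyldimethylsilyloxy)-3-methylbut-3-en-1-yl]phenol | C=C(C)[C@H](O[Si](C)(C)C(C)(C)C)Cc1c(OCC)cc(O)c(CC=C(C)C)c1O[Si](C(C)C)(C(C)C)C(C)C
A2 | alternative 1 | 2-[(2R)-2-(tert-butyldimethylsilyloxy)-3-methylbut-3-en-1-yl]-3-ethoxycyclobut-2-en-1-one | C=C(C)[C@H](O[Si](C)(C)C(C)(C)C)CC1=C(OCC)CC1=O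
A3 | alternative 1 | triisopropyl[(5-methylhex-4-en-1-yn-1-yl)oxy]silane | CC(C)=CCC#CO[Si](C(C)C)(C(C)C)C(C)C
A4 | alternative 2 | 3-(3,4-dihydroxyphenyl)-6-[(2R)-2-(methoxymethoxy)-3-methylbut-3-en-1-yl]-5,7-bis(methoxymethoxy)-8-(3-methylbut-2-en-1-yl)-4H-chromen-4-one | C=C(C)[C@H](OCOC)Cc1c(OCOC)c(CC=C(C)C)c2occ(-c3ccc(O)c(O)c3)c(=O)c2c1OCOC
A5 | alternative 2 | (E)-3-(dimethylamino)-1-{6-hydroxy-2,4-bis(methoxymethoxy)-3-[(2R)-2-(methoxymethoxy)-3-methylbut-3-en-1-yl]-5-(3-methylbut-2-en-1-yl)phenyl}prop-2-en-1-one | C=C(C)[C@H](OCOC)Cc1c(OCOC)c(CC=C(C)C)c(O)c(C(=O)/C=C/N(C)C)c1OCOC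
A6 | alternative 2 | catechol (benzene-1,2-diol) | Oc1ccccc1O
A7 | alternative 2 | ortho-benzoquinone (cyclohexa-3,5-diene-1,2-dione) | O=C1C=CC=CC1=O
A8 | alternative 3 | 3-[3,4-bis(methoxymethoxy)phenyl]-6-[(2R)-2-(methoxymethoxy)-3-methylbut-3-en-1-yl]-5,7-bis(methoxymethoxy)-8-(3-methylbut-2-en-1-yl)-4H-chromen-4-one | C=C(C)[C@H](OCOC)Cc1c(OCOC)c(CC=C(C)C)c2occ(-c3ccc(OCOC)c(OCOC)c3)c(=O)c2c1OCOC
A9 | alternative 3 | (E)-2-[3,4-bis(methoxymethoxy)phenyl]-3-methoxyprop-2-enoic acid | CO/C=C(/C(=O)O)c1ccc(OCOC)c(OCOC)c1
A10 | alternative 3 | 3,5-bis(methoxymethoxy)-4-[(2R)-2-(methoxymethoxy)-3-methylbut-3-en-1-yl]-2-(3-methylbut-2-en-1-yl)-6-(trimethylsilyl)phenyl trifluoromethanesulfonate | C=C(C)[C@H](OCOC)Cc1c(OCOC)c(CC=C(C)C)c(OS(=O)(=O)C(F)(F)F)c([Si](C)(C)C)c1OCOC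
A11 | alternative 3 | 3,5-bis(methoxymethoxy)-4-[(2R)-2-(methoxymethoxy)-3-methylbut-3-en-1-yl]-6-(3-methylbut-2-en-1-yl)benzyne (triple bond between C4a and C8a) | C=C(C)[C@H](OCOC)CC1=C(OCOC)C#CC(CC=C(C)C)=C1OCOC
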